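**Retrosynthetic overview**
1. Target 34 ⇐ macrocyclic diol 32 (C3 silyl ether) by acetylation and desilylation; the 14-membered ring is closed last, at C12–C13, by an intramolecular Nozaki–Hiyama–Kishi reaction of iodo-aldehyde 31.
2. The α-methylene lactone is made first: the C1–C14 bond comes from intermolecular allylboration of (S)-glyceraldehyde acetonide 27 with the 2-(methoxycarbonyl)allylboronate 25, with lactonisation in the same pot; the dioxolane is later cut down to the C13 aldehyde.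
3. 25 ⇐ ynoate 22 (conjugate reduction, trapping with ICH2Bpin) ⇐ terminal epoxide 18 + methyl propiolate (C1–C2 bond).
4. 18 ⇐ neryl acetate 1: C3/C4 by Sharpless epoxidation and Payne rearrangement, C7=C8 and C11=C12 by two Z-selective iodo-Wittig reactions, C8–C9 by B-alkyl Suzuki coupling.
5. Ring order: five-membered lactone (step 19), then 14-membered carbocycle (step 22).

Assumption: the target is taken exactly as drawn, (1R,3S,4S,13S,14R) with both ring alkenes Z (ring carbons cis); cembrane numbering is used (C1 lactone β-CH, C14 lactone O–CH, C15 α-carbon, C16 C=O, C17 =CH2).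

**Step 1**
Reactants: 1 neryl acetate
Product: 2 (2Z)-5-(3,3-dimethyloxiran-2-yl)-3-methylpent-2-en-1-yl acetate (racemic at the epoxide carbon)
Conditions: mCPBA (1.05 equiv), NaHCO3, CH2Cl2, 0 °C
Reagents that add atoms: mCPBA (3-chloroperoxybenzoic acid), OOC(=O)c1cccc(Cl)c1
Why: Prilezhaev epoxidation attacks the electron-rich remote trisubstituted alkene much faster than the alkene deactivated by the allylic acetate, and the racemic epoxide centre is destroyed in step 2.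

**Step 2**
Reactants: 2 (2Z)-5-(3,3-dimethyloxiran-2-yl)-3-methylpent-2-en-1-yl acetate
Product: 3 (2Z)-3-methyl-6-oxohex-2-en-1-yl acetate
Conditions: H5IO6 (1.2 equiv), THF/H2O, 0 °C to rt
Reagents that add atoms: none
Why: Periodic acid opens the epoxide to the glycol and cleaves it in the same pot (Malaprade glycol cleavage), so the aldehyde oxygen is the former epoxide oxygen and the Z-allylic acetate is untouched.

**Step 3**
Reactants: 3 (2Z)-3-methyl-6-oxohex-2-en-1-yl acetate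
Product: 4 (2Z,6Z)-7-iodo-3-methylocta-2,6-dien-1-yl acetate
Conditions: EtPPh3I, n-BuLi, THF, 0 °C; I2, −78 °C; NaN(SiMe3)2, −20 °C; then 3, −78 °C
Reagents that add atoms: ethyltriphenylphosphonium iodide, CC[P+](c1ccccc1)(c1ccccc1)c1ccccc1.[I-]; iodine, II
Why: Stork–Zhao-type Wittig olefination with the α-iodo ylide Ph3P=C(I)CH3, freshly made in the flask from the ethylphosphonium salt, goes through the kinetic cis-oxaphosphetane and gives the (Z)-2-iodoalk-2-ene (iodine cis to the chain, typically ≥ 10:1), which fixes the later C7=C8 geometry.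

**Step 4**
Reactants: 4 (2Z,6Z)-7-iodo-3-methylocta-2,6-dien-1-yl acetate
Product: 5 (2Z,6Z)-7-iodo-3-methylocta-2,6-dien-1-ol
Conditions: K2CO3 (0.2 equiv), MeOH, 0 °C to rt
Reagents that add atoms: none
Why: K2CO3-catalysed transesterification (methanolysis) removes the acetate under conditions that leave the vinyl iodide alone and frees the hydroxyl that directs the epoxidation of step 7.

**Step 5**
Reactants: 6 4-methoxybenzyl alcohol; 7 allyl bromide
Product: 8 allyl 4-methoxybenzyl ether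
Conditions: NaH, THF, 0 °C; then 7, Bu4NI (cat.), rt
Reagents that add atoms: none
Why: Williamson ether synthesis of an unhindered primary alkoxide with an allylic bromide is a clean SN2 reaction.

**Step 6**
Reactants: 8 allyl 4-methoxybenzyl ether; 5 (2Z,6Z)-7-iodo-3-methylocta-2,6-dien-1-ol
Product: 10 (2Z,6Z)-10-[(4-methoxybenzyl)oxy]-3,7-dimethyldeca-2,6-dien-1-ol, via alkylborane 9 (not isolated)
Conditions: 8, 9-BBN, THF, rt; then 5, PdCl2(dppf) (5 mol %), AsPh3, Cs2CO3, DMF/H2O, rt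
Reagents that add atoms: none
Why: Anti-Markovnikov hydroboration followed by B-alkyl Suzuki–Miyaura coupling (oxidative addition of the C–I bond to zerovalent palladium, transmetalation, reductive elimination) proceeds with retention at the vinyl iodide, so C9 ends cis to C6 (7Z) and the free allylic alcohol is tolerated.

**Step 7**
Reactants: 10 (2Z,6Z)-10-[(4-methoxybenzyl)oxy]-3,7-dimethyldeca-2,6-dien-1-ol
Product: 11 [(2R,3S)-3-{(3Z)-7-[(4-methoxybenzyl)oxy]-4-methylhept-3-en-1-yl}-3-methyloxiran-2-yl]methanol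
Conditions: Ti(OiPr)4 (1.0 equiv), D-(−)-diethyl tartrate (1.2 equiv), t-BuOOH, 4 Å MS, CH2Cl2, −20 °C
Reagents that add atoms: tert-butyl hydroperoxide, CC(C)(C)OO
Why: The Sharpless asymmetric epoxidation is directed by the allylic hydroxyl, so only the C3=C4 alkene reacts, and the Ti(OiPr)4/D-(−)-diethyl tartrate complex adds oxygen to the face that gives the (2R,3S)-epoxide, which sets C4 (S) and places C3 for the inversion of step 8.

**Step 8**
Reactants: 11 [(2R,3S)-3-{(3Z)-7-[(4-methoxybenzyl)oxy]-4-methylhept-3-en-1-yl}-3-methyloxiran-2-yl]methanol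
Product: 13 (2R,3S,6Z)-1-(tert-butylsulfanyl)-10-[(4-methoxybenzyl)oxy]-3,7-dimethyldec-6-ene-2,3-diol, via terminal epoxy alcohol 12 (not isolated)
Conditions: t-BuSH (3 equiv), 0.5 M aq NaOH, t-BuOH, 75 °C, slow addition of 11
Reagents that add atoms: 2-methylpropane-2-thiol, CC(C)(C)S
Why: In the Payne rearrangement the C2 alkoxide opens the epoxide at C3 with inversion (giving the final C3 configuration while C4 keeps its oxygen), and the thiolate then captures the terminal epoxide 12 irreversibly by SN2 attack at the primary carbon C2.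

**Step 9**
Reactants: 13 (2R,3S,6Z)-1-(tert-butylsulfanyl)-10-[(4-methoxybenzyl)oxy]-3,7-dimethyldec-6-ene-2,3-diol
Product: 14 tert-butyl{(2R,3S,6Z)-2,3-dihydroxy-10-[(4-methoxybenzyl)oxy]-3,7-dimethyldec-6-en-1-yl}methylsulfonium tetrafluoroborate (mixture at sulfur)
Conditions: Me3OBF4, CH2Cl2, 0 °C to rt; evaporate
Reagents that add atoms: trimethyloxonium tetrafluoroborate, C[O+](C)C.F[B-](F)(F)F
Why: S-Alkylation by Meerwein's salt is selective for the soft dialkyl sulfide over hydroxyl, ether and alkene groups and turns sulfur into a leaving group.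

**Step 10**
Reactants: 14 tert-butyl{(2R,3S,6Z)-2,3-dihydroxy-10-[(4-methoxybenzyl)oxy]-3,7-dimethyldec-6-en-1-yl}methylsulfonium tetrafluoroborate
Product: 12 (2S,5Z)-9-[(4-methoxybenzyl)oxy]-6-methyl-2-[(2S)-oxiran-2-yl]non-5-en-2-ol
Conditions: 10 % aq NaOH, CH2Cl2, 0 °C, 30 min
Reagents that add atoms: none
Why: Intramolecular Williamson-type 3-exo-tet displacement of the dialkyl sulfide by the C3 alkoxide closes the terminal epoxide at C2 without touching the C3 or C4 stereocentres.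

**Step 11**
Reactants: 12 (2S,5Z)-9-[(4-methoxybenzyl)oxy]-6-methyl-2-[(2S)-oxiran-2-yl]non-5-en-2-ol
Product: 15 {[(2S,5Z)-9-[(4-methoxybenzyl)oxy]-6-methyl-2-[(2S)-oxiran-2-yl]non-5-en-2-yl]oxy}trimethylsilane
Conditions: 1-(trimethylsilyl)imidazole, CH2Cl2, rt
Reagents that add atoms: 1-(trimethylsilyl)imidazole, C[Si](C)(C)n1ccnc1
Why: Silylation of the tertiary alcohol by this strong silyl donor blocks the reverse Payne rearrangement in the later basic steps and leaves the epoxide intact.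

**Step 12**
Reactants: 15 {[(2S,5Z)-9-[(4-methoxybenzyl)oxy]-6-methyl-2-[(2S)-oxiran-2-yl]non-5-en-2-yl]oxy}trimethylsilane
Product: 16 (4Z,8S)-4-methyl-8-[(2S)-oxiran-2-yl]-8-[(trimethylsilyl)oxy]non-4-en-1-ol
Conditions: DDQ, CH2Cl2/pH 7 buffer (10:1), 0 °C
Reagents that add atoms: none
Why: Oxidative cleavage of the 4-methoxybenzyl ether by DDQ (hydride abstraction to the oxocarbenium ion, then hydrolysis) is neutral and spares the epoxide, the silyl ether and the trisubstituted alkene.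

**Step 13**
Reactants: 16 (4Z,8S)-4-methyl-8-[(2S)-oxiran-2-yl]-8-[(trimethylsilyl)oxy]non-4-en-1-ol
Product: 17 (4Z,8S)-4-methyl-8-[(2S)-oxiran-2-yl]-8-[(trimethylsilyl)oxy]non-4-enal
Conditions: Dess–Martin periodinane, NaHCO3, CH2Cl2, 0 °C to rt
Reagents that add atoms: none
Why: Dess–Martin oxidation converts the primary alcohol to the aldehyde under buffered, non-acidic conditions without over-oxidation.

**Step 14**
Reactants: 17 (4Z,8S)-4-methyl-8-[(2S)-oxiran-2-yl]-8-[(trimethylsilyl)oxy]non-4-enal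
Product: 18 {[(2S,5Z,9Z)-10-iodo-6-methyl-2-[(2S)-oxiran-2-yl]undeca-5,9-dien-2-yl]oxy}trimethylsilane
Conditions: EtPPh3I, n-BuLi, THF, 0 °C; I2, −78 °C; NaN(SiMe3)2, −20 °C; then 17, −78 °C
Reagents that add atoms: ethyltriphenylphosphonium iodide, CC[P+](c1ccccc1)(c1ccccc1)c1ccccc1.[I-]; iodine, II
Why: A second Stork–Zhao-type Wittig olefination, with a fresh batch of the α-iodo ylide made in the flask, gives the (Z)-2-iodoalk-2-ene (iodine cis to C10), which fixes the later C11=C12 geometry, and the epoxide survives the ylide at low temperature.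

**Step 15**
Reactants: 18 {[(2S,5Z,9Z)-10-iodo-6-methyl-2-[(2S)-oxiran-2-yl]undeca-5,9-dien-2-yl]oxy}trimethylsilane; 19 methyl propiolate
Product: 21 methyl (5S,6S,9Z,13Z)-5-hydroxy-14-iodo-6,10-dimethyl-6-[(trimethylsilyl)oxy]pentadeca-9,13-dien-2-ynoate, via lithium methyl propiolate 20 (not isolated)
Conditions: 19, n-BuLi, THF, −90 °C; BF3·OEt2; then 18, −78 °C
Reagents that add atoms: none
Why: Yamaguchi–Hirao alkynylation (BF3-assisted SN2 opening of the epoxide by the lithium acetylide at the terminal carbon C2) forms the C1–C2 bond and frees the C3 hydroxyl without changing C3 or C4.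

**Step 16**
Reactants: 21 methyl (5S,6S,9Z,13Z)-5-hydroxy-14-iodo-6,10-dimethyl-6-[(trimethylsilyl)oxy]pentadeca-9,13-dien-2-ynoate
Product: 22 methyl (5S,6S,9Z,13Z)-5-[(tert-butyldimethylsilyl)oxy]-14-iodo-6,10-dimethyl-6-[(trimethylsilyl)oxy]pentadeca-9,13-dien-2-ynoate
Conditions: TBSOTf, 2,6-lutidine, CH2Cl2, −78 to 0 °C
Reagents that add atoms: TBSOTf (tert-butyldimethylsilyl triflate), CC(C)(C)[Si](C)(C)OS(=O)(=O)C(F)(F)F
Why: Silylation by the triflate protects the hindered secondary C3 alcohol as a robust ether that is kept until the last step.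

**Step 17**
Reactants: 22 methyl (5S,6S,9Z,13Z)-5-[(tert-butyldimethylsilyl)oxy]-14-iodo-6,10-dimethyl-6-[(trimethylsilyl)oxy]pentadeca-9,13-dien-2-ynoate; 23 2-(iodomethyl)-4,4,5,5-tetramethyl-1,3,2-dioxaborolane
Product: 25 methyl (2Z,5S,6S,9Z,13Z)-5-[(tert-butyldimethylsilyl)oxy]-14-iodo-6,10-dimethyl-2-[(4,4,5,5-tetramethyl-1,3,2-dioxaborolan-2-yl)methyl]-6-[(trimethylsilyl)oxy]pentadeca-2,9,13-trienoate, via aluminium allenolate 24 (not isolated)
Conditions: i-Bu2AlH, HMPA, THF, 0 °C; then 22, 0 °C; then 23, rt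
Reagents that add atoms: none
Why: Conjugate hydroalumination of the ynoate by the i-Bu2AlH–HMPA complex gives the aluminium allenolate 24, which is C-alkylated by the iodomethylboronate from the side of the small hydrogen, so the C2 chain ends cis to the ester and trans to the CH2B group.

**Step 18**
Reactants: 26 (R)-solketal, [(4R)-2,2-dimethyl-1,3-dioxolan-4-yl]methanol
Product: 27 (S)-glyceraldehyde acetonide, (4S)-2,2-dimethyl-1,3-dioxolane-4-carbaldehyde
Conditions: Dess–Martin periodinane, NaHCO3, CH2Cl2, 0 °C to rt; used at once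
Reagents that add atoms: none
Why: Dess–Martin oxidation gives the configurationally labile α-alkoxy aldehyde under mild buffered conditions, and immediate use avoids racemisation.

**Step 19**
Reactants: 25 methyl (2Z,5S,6S,9Z,13Z)-5-[(tert-butyldimethylsilyl)oxy]-14-iodo-6,10-dimethyl-2-[(4,4,5,5-tetramethyl-1,3,2-dioxaborolan-2-yl)methyl]-6-[(trimethylsilyl)oxy]pentadeca-2,9,13-trienoate; 27 (S)-glyceraldehyde acetonide
Product: 29 (4R,5R)-4-{(2S,3S,6Z,10Z)-2-[(tert-butyldimethylsilyl)oxy]-11-iodo-3,7-dimethyl-3-[(trimethylsilyl)oxy]dodeca-6,10-dien-1-yl}-5-[(4S)-2,2-dimethyl-1,3-dioxolan-4-yl]-3-methylideneoxolan-2-one, via pinacol borate adduct 28 (not isolated)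
Conditions: 27 (3 equiv), toluene, 4 Å MS, 50 °C, 72 h; then 90 °C, 8 h
Reagents that add atoms: none
Why: Carbonyl allylation (allylboration) through a closed chair transition state puts the C2 substituent, which is trans to the CH2B group, equatorial and so gives the 1,14-anti adduct (trans lactone once the borate oxygen closes onto the ester), while Felkin–Anh attack anti to the α-C–O bond of 27 gives the anti relation to the dioxolane oxygen, which together set C14 (R) and C1 (R), the dioxolane centre being only a controller that is cut away in step 21.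

**Step 20**
Reactants: 29 (4R,5R)-4-{(2S,3S,6Z,10Z)-2-[(tert-butyldimethylsilyl)oxy]-11-iodo-3,7-dimethyl-3-[(trimethylsilyl)oxy]dodeca-6,10-dien-1-yl}-5-[(4S)-2,2-dimethyl-1,3-dioxolan-4-yl]-3-methylideneoxolan-2-one
Product: 30 (4R,5R)-4-{(2S,3S,6Z,10Z)-2-[(tert-butyldimethylsilyl)oxy]-3-hydroxy-11-iodo-3,7-dimethyldodeca-6,10-dien-1-yl}-5-[(1S)-1,2-dihydroxyethyl]-3-methylideneoxolan-2-one
Conditions: AcOH/H2O/THF (3:1:1), 40 °C
Reagents that add atoms: none
Why: Mild acid hydrolysis removes the terminal isopropylidene acetal and the labile tertiary trimethylsilyl ether, while the hindered secondary tert-butyldimethylsilyl ether and the lactone survive.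

**Step 21**
Reactants: 30 (4R,5R)-4-{(2S,3S,6Z,10Z)-2-[(tert-butyldimethylsilyl)oxy]-3-hydroxy-11-iodo-3,7-dimethyldodeca-6,10-dien-1-yl}-5-[(1S)-1,2-dihydroxyethyl]-3-methylideneoxolan-2-one
Product: 31 (2R,3R)-3-{(2S,3S,6Z,10Z)-2-[(tert-butyldimethylsilyl)oxy]-3-hydroxy-11-iodo-3,7-dimethyldodeca-6,10-dien-1-yl}-4-methylidene-5-oxooxolane-2-carbaldehyde
Conditions: NaIO4, THF/pH 7 buffer, 0 °C; used at once
Reagents that add atoms: none
Why: Malaprade glycol cleavage by periodate acts only on the free vicinal diol and gives the C13 aldehyde without epimerising C14.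

**Step 22**
Reactants: 31 (2R,3R)-3-{(2S,3S,6Z,10Z)-2-[(tert-butyldimethylsilyl)oxy]-3-hydroxy-11-iodo-3,7-dimethyldodeca-6,10-dien-1-yl}-4-methylidene-5-oxooxolane-2-carbaldehyde
Product: 32 (1R,3S,4S,7Z,11Z,13S,14R)-3-[(tert-butyldimethylsilyl)oxy]-4,13-dihydroxycembra-7,11,15(17)-trien-16,14-olide
Conditions: CrCl2 (15 equiv), NiCl2 (0.15 equiv), DMSO/THF (3:1), 2 mM, rt, syringe-pump addition
Reagents that add atoms: none
Why: The intramolecular Nozaki–Hiyama–Kishi reaction (nickel-catalysed insertion into the C–I bond, transmetalation to a vinyl species of trivalent chromium, addition to the aldehyde) closes the 14-membered ring at C12–C13 with retention of the 11Z geometry and, by Felkin–Anh attack anti to the lactone C–O bond at C14, gives the 13,14-anti alcohol (13S).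

**Step 23**
Reactants: 32 (1R,3S,4S,7Z,11Z,13S,14R)-3-[(tert-butyldimethylsilyl)oxy]-4,13-dihydroxycembra-7,11,15(17)-trien-16,14-olide
Product: 33 (1R,3S,4S,7Z,11Z,13S,14R)-4,13-diacetoxy-3-[(tert-butyldimethylsilyl)oxy]cembra-7,11,15(17)-trien-16,14-olide
Conditions: Ac2O (excess), DMAP (2 equiv), Et3N, CH2Cl2, 40 °C
Reagents that add atoms: acetic anhydride, CC(=O)OC(C)=O
Why: DMAP-catalysed acylation with excess anhydride acetylates both the secondary allylic C13 hydroxyl and the tertiary C4 hydroxyl while the C3 oxygen is masked.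

**Step 24**
Reactants: 33 (1R,3S,4S,7Z,11Z,13S,14R)-4,13-diacetoxy-3-[(tert-butyldimethylsilyl)oxy]cembra-7,11,15(17)-trien-16,14-olide
Product: 34 (1R,3S,4S,7Z,11Z,13S,14R)-4,13-diacetoxy-3-hydroxycembra-7,11,15(17)-trien-16,14-olide (CNP0127975.1)
Conditions: HF·pyridine, pyridine, THF, 0 °C to rt
Reagents that add atoms: none
Why: Fluoride-mediated desilylation under buffered, weakly acidic conditions frees the C3 hydroxyl without 1,2-acyl migration from the tertiary acetate or addition to the methylene lactone.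

**Compound list**
1 | neryl acetate, (2Z)-3,7-dimethylocta-2,6-dien-1-yl acetate | CC(C)=CCC/C(C)=C\COC(C)=O | starting material
2 | (2Z)-5-(3,3-dimethyloxiran-2-yl)-3-methylpent-2-en-1-yl acetate (racemic epoxide) | CC1(C)OC1CC/C(C)=C\COC(C)=O | intermediate
3 | (2Z)-3-methyl-6-oxohex-2-en-1-yl acetate | O=CCC/C(C)=C\COC(C)=O | intermediate
4 | (2Z,6Z)-7-iodo-3-methylocta-2,6-dien-1-yl acetate | C/C(I)=C/CC/C(C)=C\COC(C)=O | intermediate
5 | (2Z,6Z)-7-iodo-3-methylocta-2,6-dien-1-ol | C/C(I)=C/CC/C(C)=C\CO | intermediate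
6 | 4-methoxybenzyl alcohol | COc1ccc(CO)cc1 | starting material
7 | allyl bromide | C=CCBr | starting material
8 | allyl 4-methoxybenzyl ether | C=CCOCc1ccc(OC)cc1 | intermediate
9 | 9-{3-[(4-methoxybenzyl)oxy]propyl}-9-borabicyclo[3.3.1]nonane | COc1ccc(COCCCB2C3CCCC2CCC3)cc1 | intermediate
10 | (2Z,6Z)-10-[(4-methoxybenzyl)oxy]-3,7-dimethyldeca-2,6-dien-1-ol | OC/C=C(/C)CC/C=C(/C)CCCOCc1ccc(OC)cc1 | intermediate
11 | [(2R,3S)-3-{(3Z)-7-[(4-methoxybenzyl)oxy]-4-methylhept-3-en-1-yl}-3-methyloxiran-2-yl]methanol | OC[C@H]1O[C@@]1(C)CC/C=C(/C)CCCOCc1ccc(OC)cc1 | intermediate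
12 | (2S,5Z)-9-[(4-methoxybenzyl)oxy]-6-methyl-2-[(2S)-oxiran-2-yl]non-5-en-2-ol | C1O[C@@H]1[C@@](C)(O)CC/C=C(/C)CCCOCc1ccc(OC)cc1 | intermediate
13 | (2R,3S,6Z)-1-(tert-butylsulfanyl)-10-[(4-methoxybenzyl)oxy]-3,7-dimethyldec-6-ene-2,3-diol | CC(C)(C)SC[C@H](O)[C@@](C)(O)CC/C=C(/C)CCCOCc1ccc(OC)cc1 | intermediate
14 | tert-butyl{(2R,3S,6Z)-2,3-dihydroxy-10-[(4-methoxybenzyl)oxy]-3,7-dimethyldec-6-en-1-yl}methylsulfonium tetrafluoroborate | C[S+](C[C@H](O)[C@@](C)(O)CC/C=C(/C)CCCOCc1ccc(OC)cc1)C(C)(C)C.F[B-](F)(F)F | intermediate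
15 | {[(2S,5Z)-9-[(4-methoxybenzyl)oxy]-6-methyl-2-[(2S)-oxiran-2-yl]non-5-en-2-yl]oxy}trimethylsilane | C1O[C@@H]1[C@@](C)(O[Si](C)(C)C)CC/C=C(/C)CCCOCc1ccc(OC)cc1 | intermediate
16 | (4Z,8S)-4-methyl-8-[(2S)-oxiran-2-yl]-8-[(trimethylsilyl)oxy]non-4-en-1-ol | C1O[C@@H]1[C@@](C)(O[Si](C)(C)C)CC/C=C(/C)CCCO | intermediate
17 | (4Z,8S)-4-methyl-8-[(2S)-oxiran-2-yl]-8-[(trimethylsilyl)oxy]non-4-enal | C1O[C@@H]1[C@@](C)(O[Si](C)(C)C)CC/C=C(/C)CCC=O | intermediate
18 | {[(2S,5Z,9Z)-10-iodo-6-methyl-2-[(2S)-oxiran-2-yl]undeca-5,9-dien-2-yl]oxy}trimethylsilane | C1O[C@@H]1[C@@](C)(O[Si](C)(C)C)CC/C=C(/C)CC/C=C(/C)I | intermediate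
19 | methyl propiolate | C#CC(=O)OC | starting material
20 | lithium methyl propiolate | [Li]C#CC(=O)OC | intermediate
21 | methyl (5S,6S,9Z,13Z)-5-hydroxy-14-iodo-6,10-dimethyl-6-[(trimethylsilyl)oxy]pentadeca-9,13-dien-2-ynoate | COC(=O)C#CC[C@H](O)[C@@](C)(O[Si](C)(C)C)CC/C=C(/C)CC/C=C(/C)I | intermediate
22 | methyl (5S,6S,9Z,13Z)-5-[(tert-butyldimethylsilyl)oxy]-14-iodo-6,10-dimethyl-6-[(trimethylsilyl)oxy]pentadeca-9,13-dien-2-ynoate | COC(=O)C#CC[C@H](O[Si](C)(C)C(C)(C)C)[C@@](C)(O[Si](C)(C)C)CC/C=C(/C)CC/C=C(/C)I | intermediate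
23 | 2-(iodomethyl)-4,4,5,5-tetramethyl-1,3,2-dioxaborolane | CC1(C)OB(CI)OC1(C)C | starting material
24 | diisobutylaluminium allenolate of 22 (O-aluminated methyl 2,3-dienoate) | COC(O[Al](CC(C)C)CC(C)C)=C=CC[C@H](O[Si](C)(C)C(C)(C)C)[C@@](C)(O[Si](C)(C)C)CC/C=C(/C)CC/C=C(/C)I | intermediate
25 | methyl (2Z,5S,6S,9Z,13Z)-5-[(tert-butyldimethylsilyl)oxy]-14-iodo-6,10-dimethyl-2-[(4,4,5,5-tetramethyl-1,3,2-dioxaborolan-2-yl)methyl]-6-[(trimethylsilyl)oxy]pentadeca-2,9,13-trienoate | COC(=O)/C(CB1OC(C)(C)C(C)(C)O1)=C\C[C@H](O[Si](C)(C)C(C)(C)C)[C@@](C)(O[Si](C)(C)C)CC/C=C(/C)CC/C=C(/C)I | intermediate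
26 | (R)-solketal, [(4R)-2,2-dimethyl-1,3-dioxolan-4-yl]methanol | OC[C@@H]1COC(C)(C)O1 | starting material
27 | (S)-glyceraldehyde acetonide, (4S)-2,2-dimethyl-1,3-dioxolane-4-carbaldehyde | O=C[C@@H]1COC(C)(C)O1 | intermediate
28 | pinacol borate of the anti homoallylic alcohol (open-chain methyl ester before lactonisation) | C=C(C(=O)OC)[C@@H](C[C@H](O[Si](C)(C)C(C)(C)C)[C@@](C)(O[Si](C)(C)C)CC/C=C(/C)CC/C=C(/C)I)[C@@H](OB1OC(C)(C)C(C)(C)O1)[C@@H]1COC(C)(C)O1 | intermediate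
29 | (4R,5R)-4-{(2S,3S,6Z,10Z)-2-[(tert-butyldimethylsilyl)oxy]-11-iodo-3,7-dimethyl-3-[(trimethylsilyl)oxy]dodeca-6,10-dien-1-yl}-5-[(4S)-2,2-dimethyl-1,3-dioxolan-4-yl]-3-methylideneoxolan-2-one | C=C1C(=O)O[C@@H]([C@@H]2COC(C)(C)O2)[C@@H]1C[C@H](O[Si](C)(C)C(C)(C)C)[C@@](C)(O[Si](C)(C)C)CC/C=C(/C)CC/C=C(/C)I | intermediate
30 | (4R,5R)-4-{(2S,3S,6Z,10Z)-2-[(tert-butyldimethylsilyl)oxy]-3-hydroxy-11-iodo-3,7-dimethyldodeca-6,10-dien-1-yl}-5-[(1S)-1,2-dihydroxyethyl]-3-methylideneoxolan-2-one | C=C1C(=O)O[C@@H]([C@@H](O)CO)[C@@H]1C[C@H](O[Si](C)(C)C(C)(C)C)[C@@](C)(O)CC/C=C(/C)CC/C=C(/C)I | intermediate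
31 | (2R,3R)-3-{(2S,3S,6Z,10Z)-2-[(tert-butyldimethylsilyl)oxy]-3-hydroxy-11-iodo-3,7-dimethyldodeca-6,10-dien-1-yl}-4-methylidene-5-oxooxolane-2-carbaldehyde | C=C1C(=O)O[C@@H](C=O)[C@@H]1C[C@H](O[Si](C)(C)C(C)(C)C)[C@@](C)(O)CC/C=C(/C)CC/C=C(/C)I | intermediate
32 | (1R,3S,4S,7Z,11Z,13S,14R)-3-[(tert-butyldimethylsilyl)oxy]-4,13-dihydroxycembra-7,11,15(17)-trien-16,14-olide | C=C1C(=O)O[C@@H]2[C@@H]1C[C@H](O[Si](C)(C)C(C)(C)C)[C@@](C)(O)CC/C=C(/C)CC/C=C(/C)[C@@H]2O | intermediate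
33 | (1R,3S,4S,7Z,11Z,13S,14R)-4,13-diacetoxy-3-[(tert-butyldimethylsilyl)oxy]cembra-7,11,15(17)-trien-16,14-olide | C=C1C(=O)O[C@@H]2[C@@H]1C[C@H](O[Si](C)(C)C(C)(C)C)[C@@](C)(OC(C)=O)CC/C=C(/C)CC/C=C(/C)[C@@H]2OC(C)=O | intermediate
34 | (1R,3S,4S,7Z,11Z,13S,14R)-4,13-diacetoxy-3-hydroxycembra-7,11,15(17)-trien-16,14-olide (CNP0127975.1) | C=C1C(=O)O[C@@H]2[C@@H]1C[C@H](O)[C@@](C)(OC(C)=O)CC/C=C(/C)CC/C=C(/C)[C@@H]2OC(C)=O | target

**Totals**
Total step count: 24. Longest linear sequence: 22 steps (1–4, 6–17, 19–24, from neryl acetate); steps 5 and 18 are one-step side branches.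

**Three steps most likely to fail**

Step 19 (the allylboration) is the least precedented step: the ester-deactivated boronate may add slowly, and the Felkin preference of 27 with this reagent geometry may be only moderate. The fallback sets out from 25 and hands face selection to a catalyst. 25 is combined with achiral (tert-butyldimethylsilyloxy)acetaldehyde and the chiral phosphoric acid (R)-TRIP (5 mol %, toluene, 4 Å MS, −30 °C to rt, then 80 °C). The same chair transition state gives the anti adduct, which closes to (4R,5R)-5-{[(tert-butyldimethylsilyl)oxy]methyl}-4-{(2S,3S,6Z,10Z)-2-[(tert-butyldimethylsilyl)oxy]-11-iodo-3,7-dimethyl-3-[(trimethylsilyl)oxy]dodeca-6,10-dien-1-yl}-3-methylideneoxolan-2-one F1; (R)-TRIP is chosen by analogy with simple crotylboronates, and the other enantiomer is used if the sense is reversed. HF·pyridine/pyridine in THF at 0 °C removes the primary silyl ether and the trimethylsilyl ether but not the hindered secondary one, giving (4R,5R)-4-{(2S,3S,6Z,10Z)-2-[(tert-butyldimethylsilyl)oxy]-3-hydroxy-11-iodo-3,7-dimethyldodeca-6,10-dien-1-yl}-5-(hydroxymethyl)-3-methylideneoxolan-2-one F2. Dess–Martin oxidation of the primary alcohol then gives 31, where the route is rejoined.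

Step 22 (the ring closure) may favour the wrong C13 epimer, because the macrocyclic transition state can override the Felkin preference. The fallback sets out from 31 and sets C13 by reduction instead of by addition. The crude closure product, mainly (1R,3S,4S,7Z,11Z,13R,14R)-3-[(tert-butyldimethylsilyl)oxy]-4,13-dihydroxycembra-7,11,15(17)-trien-16,14-olide F3, is oxidised with Dess–Martin periodinane; the tertiary C4 hydroxyl is inert. This gives the Z-enone (1R,3S,4S,7Z,11Z,14R)-3-[(tert-butyldimethylsilyl)oxy]-4-hydroxy-13-oxocembra-7,11,15(17)-trien-16,14-olide F4. Reagent-controlled Corey–Bakshi–Shibata reduction with (S)-2-methyl-CBS-oxazaborolidine and catecholborane in toluene at −78 °C (alkenyl as the large group) then gives 32.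

Step 23 (bis-acetylation) may stall at the tertiary C4 hydroxyl, which sits next to the bulky C3 silyl ether. The fallback sets out from 32 and delivers the tertiary acetate through a cyclic orthoester. Ac2O/pyridine with catalytic DMAP at 0 °C acetylates only C13, giving (1R,3S,4S,7Z,11Z,13S,14R)-13-acetoxy-3-[(tert-butyldimethylsilyl)oxy]-4-hydroxycembra-7,11,15(17)-trien-16,14-olide F5. HF·pyridine then gives (1R,3S,4S,7Z,11Z,13S,14R)-13-acetoxy-3,4-dihydroxycembra-7,11,15(17)-trien-16,14-olide F6. Trimethyl orthoacetate with PPTS in CH2Cl2 converts this diol into the 3,4-O-(1-methoxyethylidene) orthoester of the 13-acetate F7. Brief hydrolysis in 80 % aqueous AcOH at rt opens the orthoester kinetically with the acyl group left on the more hindered tertiary oxygen, giving 34; the minor 3-acetate regioisomer is removed by chromatography.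

**Further compounds**
F1 | step 19 | (4R,5R)-5-{[(tert-butyldimethylsilyl)oxy]methyl}-4-{(2S,3S,6Z,10Z)-2-[(tert-butyldimethylsilyl)oxy]-11-iodo-3,7-dimethyl-3-[(trimethylsilyl)oxy]dodeca-6,10-dien-1-yl}-3-methylideneoxolan-2-one | C=C1C(=O)O[C@@H](CO[Si](C)(C)C(C)(C)C)[C@@H]1C[C@H](O[Si](C)(C)C(C)(C)C)[C@@](C)(O[Si](C)(C)C)CC/C=C(/C)CC/C=C(/C)I
F2 | step 19 | (4R,5R)-4-{(2S,3S,6Z,10Z)-2-[(tert-butyldimethylsilyl)oxy]-3-hydroxy-11-iodo-3,7-dimethyldodeca-6,10-dien-1-yl}-5-(hydroxymethyl)-3-methylideneoxolan-2-one | C=C1C(=O)O[C@@H](CO)[C@@H]1C[C@H](O[Si](C)(C)C(C)(C)C)[C@@](C)(O)CC/C=C(/C)CC/C=C(/C)I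
F3 | step 22 | (1R,3S,4S,7Z,11Z,13R,14R)-3-[(tert-butyldimethylsilyl)oxy]-4,13-dihydroxycembra-7,11,15(17)-trien-16,14-olide | C=C1C(=O)O[C@@H]2[C@@H]1C[C@H](O[Si](C)(C)C(C)(C)C)[C@@](C)(O)CC/C=C(/C)CC/C=C(/C)[C@H]2O
F4 | step 22 | (1R,3S,4S,7Z,11Z,14R)-3-[(tert-butyldimethylsilyl)oxy]-4-hydroxy-13-oxocembra-7,11,15(17)-trien-16,14-olide | C=C1C(=O)O[C@@H]2[C@@H]1C[C@H](O[Si](C)(C)C(C)(C)C)[C@@](C)(O)CC/C=C(/C)CC/C=C(/C)C2=O
F5 | step 23 | (1R,3S,4S,7Z,11Z,13S,14R)-13-acetoxy-3-[(tert-butyldimethylsilyl)oxy]-4-hydroxycembra-7,11,15(17)-trien-16,14-olide | C=C1C(=O)O[C@@H]2[C@@H]1C[C@H](O[Si](C)(C)C(C)(C)C)[C@@](C)(O)CC/C=C(/C)CC/C=C(/C)[C@@H]2OC(C)=O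
F6 | step 23 | (1R,3S,4S,7Z,11Z,13S,14R)-13-acetoxy-3,4-dihydroxycembra-7,11,15(17)-trien-16,14-olide | C=C1C(=O)O[C@@H]2[C@@H]1C[C@H](O)[C@@](C)(O)CC/C=C(/C)CC/C=C(/C)[C@@H]2OC(C)=O
F7 | step 23 | 3,4-O-(1-methoxyethylidene) orthoester of F6 (mixture at the orthoester carbon) | C=C1C(=O)O[C@@H]2[C@@H]1C[C@@H]3OC(C)(OC)O[C@@]3(C)CC/C=C(/C)CC/C=C(/C)[C@@H]2OC(C)=O
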